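**Retrosynthetic overview**

1. Both flavone C2–aryl bonds are cut at once. The C2–C1′ bond to the anisole ring (para to OMe) and its twin to the phenoxy ring (para to the ether oxygen) come from one three-component Pd(II) oxidative boron-Heck union of a diaryl ether bis(boronate) with two molecules of 5,7-bis(benzyloxy)chromone.
2. Enabling feature: in each γ-pyranone ring (O1, C2, C3, C4, C4a, C8a) the C2–H carbon is the β-carbon of the vinylogous ester O1–C2=C3–C4=O. Aryl–Pd adds there and β-hydride elimination restores the flavone oxidation level. The two identical chromone units sit para to oxygen on the two rings of the 2-aryloxyanisole core, where C–B bonds are easily placed.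
3. The bis(boronate) comes from 5-bromoguaiacol by O-arylation (diaryl ether C–O bond) and double Miyaura borylation. The chromone comes from phloroacetophenone by dibenzylation and enaminone annulation.
4. Ring order: all benzene rings are purchased. The pyranone ring is closed once on the small fragment (step 4) and used twice. No ring is formed afterwards, and global debenzylation ends the route.

Key step: step 5

Remark on the chemistry: the target has no stereocentre or other stereogenic element, so it is one achiral compound and no step has to control configuration.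

Convention: partly reacted species of the multifold identical steps 2, 3 and 6 are not numbered. In step 5 the two mono-arylated boronates are numbered, because the second coupling is the critical event.

**Route**

Step 1
Reactants: 1 5-bromo-2-methoxyphenol; 2 bis(4-bromophenyl)iodonium trifluoromethanesulfonate
Product: 3 4-bromo-2-(4-bromophenoxy)-1-methoxybenzene
Conditions: t-BuOK (1.1 equiv), THF, 0 °C; then 2 (1.2 equiv), rt to 40 °C
Reagents that add atoms: none
Why: Metal-free O-arylation of the phenoxide with a symmetric diaryliodonium salt (ligand coupling at iodine(III)) should give the diaryl ether under mild conditions without touching either C–Br bond.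

Step 2
Reactants: 3 4-bromo-2-(4-bromophenoxy)-1-methoxybenzene
Product: 4 2-[4-methoxy-3-[4-(4,4,5,5-tetramethyl-1,3,2-dioxaborolan-2-yl)phenoxy]phenyl]-4,4,5,5-tetramethyl-1,3,2-dioxaborolane
Conditions: B2pin2 (2.6 equiv), PdCl2(dppf) (6 mol%), KOAc (6 equiv), 1,4-dioxane, 90 °C
Reagents that add atoms: bis(pinacolato)diboron, CC1(C)OB(OC1(C)C)B1OC(C)(C)C(C)(C)O1
Why: Twofold Miyaura borylation should convert both aryl bromides, since KOAc is too weak a base to drive Suzuki coupling of the product with remaining bromide.

Step 3
Reactants: 5 2',4',6'-trihydroxyacetophenone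
Product: 6 1-[2,4-bis(benzyloxy)-6-hydroxyphenyl]ethanone
Conditions: BnBr (2.05 equiv), K2CO3 (2.2 equiv), DMF, 0 °C to rt
Reagents that add atoms: benzyl bromide, BrCc1ccccc1
Why: Williamson etherification should stop at the dibenzyl ether, because the last hydroxyl is hydrogen-bonded to the acetyl carbonyl and is the least reactive; it is kept for the ring closure.

Step 4
Reactants: 6 1-[2,4-bis(benzyloxy)-6-hydroxyphenyl]ethanone
Product: 8 5,7-bis(benzyloxy)-4H-chromen-4-one, via enaminone 7 (not isolated)
Conditions: DMF-DMA (3 equiv), toluene, 100 °C; evaporate; then AcOH, 90 °C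
Reagents that add atoms: N,N-dimethylformamide dimethyl acetal, COC(OC)N(C)C
Why: Condensation of the methyl ketone with DMF-DMA should give the (E)-enaminone, and acid then promotes 6-endo oxa-Michael addition of the free phenol and loss of dimethylamine (enaminone route to 3-unsubstituted chromones), leaving C2–H free.

Step 5
Reactants: 4 the bis(pinacol boronate) (1 equiv, added slowly); 8 5,7-bis(benzyloxy)-4H-chromen-4-one (3 equiv, excess recoverable)
Product: 11 5,7,5'',7''-tetra-O-benzyl-4'-O-methylochnaflavone, via anisole-ring mono-flavone boronate 9 (not isolated), via phenoxy-ring mono-flavone boronate 10 (not isolated)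
Conditions: Pd(TFA)2 (20 mol%), 5-nitro-1,10-phenanthroline (30 mol%), O2 (1 atm), DMSO, 100 °C
Reagents that add atoms: none
Why: Each C–B bond of 4 transmetalates to the phenanthroline-ligated Pd(II) trifluoroacetate, the aryl–Pd adds syn across C2=C3 of 8 with the aryl group going to C2 and palladium to C3 as a C-bound enolate, this enolate epimerises through its O-bound form so that syn β-hydride elimination restores C2=C3, and O2 reoxidises the reduced palladium. The closest known reaction type is the Pd(II)-catalysed oxidative boron-Heck C2-arylation of chromones with arylboron reagents to flavones, run here twice in one flask on a bis(boronate) so that three components are joined around the diaryl ether core. No ring is closed and no stereocentre is formed. The step needs C2 over C3 regioselectivity, which the enone polarisation of the γ-pyranone secures, and site fidelity on the arene, which the two C–B bonds secure by ipso substitution para to OMe on the anisole ring and para to the ether oxygen on the phenoxy ring. It also needs the second arylation to outrun oxidative homocoupling and protodeboronation, for which 8 is used in excess and 4 is added slowly; benzyl ethers, the aryl methyl ether and the diaryl ether should be inert to Pd(II)/O2 in DMSO.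

Step 6
Reactants: 11 5,7,5'',7''-tetra-O-benzyl-4'-O-methylochnaflavone
Product: 12 4'-O-methylochnaflavone
Conditions: H2 (1 atm), 10% Pd/C, THF–MeOH, rt
Reagents that add atoms: none
Why: Catalytic hydrogenolysis should cleave the four benzyl aryl ethers, while the aryl methyl ether, the diaryl ether and the cross-conjugated C2=C3 bonds of the pyranones are expected to survive at 1 atm and room temperature.

**Compound list**

1 | 5-bromo-2-methoxyphenol (5-bromoguaiacol) | COc1ccc(Br)cc1O | starting material
2 | bis(4-bromophenyl)iodonium trifluoromethanesulfonate | Brc1ccc([I+]c2ccc(Br)cc2)cc1.[O-]S(=O)(=O)C(F)(F)F | starting material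
3 | 4-bromo-2-(4-bromophenoxy)-1-methoxybenzene | COc1ccc(Br)cc1Oc1ccc(Br)cc1 | intermediate
4 | 2-[4-methoxy-3-[4-(4,4,5,5-tetramethyl-1,3,2-dioxaborolan-2-yl)phenoxy]phenyl]-4,4,5,5-tetramethyl-1,3,2-dioxaborolane | COc1ccc(B2OC(C)(C)C(C)(C)O2)cc1Oc1ccc(B2OC(C)(C)C(C)(C)O2)cc1 | intermediate
5 | 2',4',6'-trihydroxyacetophenone (phloroacetophenone) | CC(=O)c1c(O)cc(O)cc1O | starting material
6 | 1-[2,4-bis(benzyloxy)-6-hydroxyphenyl]ethanone | CC(=O)c1c(O)cc(OCc2ccccc2)cc1OCc1ccccc1 | intermediate
7 | (E)-1-[2,4-bis(benzyloxy)-6-hydroxyphenyl]-3-(dimethylamino)prop-2-en-1-one (formed in the flask in step 4) | CN(C)/C=C/C(=O)c1c(O)cc(OCc2ccccc2)cc1OCc1ccccc1 | intermediate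
8 | 5,7-bis(benzyloxy)-4H-chromen-4-one | O=c1ccoc2cc(OCc3ccccc3)cc(OCc3ccccc3)c12 | intermediate
9 | 5,7-bis(benzyloxy)-2-[4-methoxy-3-[4-(4,4,5,5-tetramethyl-1,3,2-dioxaborolan-2-yl)phenoxy]phenyl]-4H-chromen-4-one (formed in the flask in step 5) | COc1ccc(-c2cc(=O)c3c(OCc4ccccc4)cc(OCc4ccccc4)cc3o2)cc1Oc1ccc(B2OC(C)(C)C(C)(C)O2)cc1 | intermediate
10 | 5,7-bis(benzyloxy)-2-[4-[2-methoxy-5-(4,4,5,5-tetramethyl-1,3,2-dioxaborolan-2-yl)phenoxy]phenyl]-4H-chromen-4-one (formed in the flask in step 5) | COc1ccc(B2OC(C)(C)C(C)(C)O2)cc1Oc1ccc(-c2cc(=O)c3c(OCc4ccccc4)cc(OCc4ccccc4)cc3o2)cc1 | intermediate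
11 | 5,7-bis(benzyloxy)-2-[4-[5-[5,7-bis(benzyloxy)-4-oxo-4H-chromen-2-yl]-2-methoxyphenoxy]phenyl]-4H-chromen-4-one (5,7,5'',7''-tetra-O-benzyl-4'-O-methylochnaflavone) | COc1ccc(-c2cc(=O)c3c(OCc4ccccc4)cc(OCc4ccccc4)cc3o2)cc1Oc1ccc(-c2cc(=O)c3c(OCc4ccccc4)cc(OCc4ccccc4)cc3o2)cc1 | intermediate
12 | 4'-O-methylochnaflavone, 5,7-dihydroxy-2-[4-[5-(5,7-dihydroxy-4-oxo-4H-chromen-2-yl)-2-methoxyphenoxy]phenyl]-4H-chromen-4-one | COc1ccc(-c2cc(=O)c3c(O)cc(O)cc3o2)cc1Oc1ccc(-c2cc(=O)c3c(O)cc(O)cc3o2)cc1 | target

**Step count**

Total steps: 6. Longest linear sequence: 4 steps (1 → 2 → 5 → 6, or 3 → 4 → 5 → 6).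

**Steps most likely to fail**

Step 5. Oxidative homocoupling, protodeboronation or hydroxylation of the boronate may outpace insertion into the electron-rich chromone, or the reaction may stall after the first arylation. The fallback separates C–C bond formation from oxidation. It sets out from 4 and 8: Rh(I)-catalysed twofold Hayashi–Miyaura 1,4-addition ([Rh(cod)OH]2 5 mol%, KOH 20 mol%, dioxane–H2O, 60 °C, argon) should give the bis-flavanone F1 as a mixture of diastereomers. Dehydrogenation with I2 (cat.) in DMSO at 120 °C then erases both C2 stereocentres and returns to the route at 11.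

Step 6. The pyranone C2=C3 bonds may be over-reduced, or the hydrogenolysis may stall when partly debenzylated material precipitates on the catalyst. The fallback changes the reaction type from reductive C–O cleavage to Lewis-acid benzyl transfer. It sets out from 11: BCl3 (excess) with pentamethylbenzene as benzyl cation scavenger, CH2Cl2, −78 to −40 °C, then methanol and aqueous work-up, returning at 12. The 4'-OMe should survive because BCl3 cleaves methyl ethers only when they are chelated next to a carbonyl. This fallback makes no new compound (F0).

Step 2. Suzuki-type oligomerisation between borylated and brominated ends, or protodehalogenation on the electron-rich rings, may erode the double borylation. The fallback replaces palladium catalysis by organolithium chemistry. It sets out from 3: twofold bromine–lithium exchange (n-BuLi, THF, −78 °C) in the presence of B(OiPr)3, followed by aqueous HCl, should give the bis(boronic acid) F2. Condensation with pinacol (MgSO4, THF, rt) returns to the route at 4.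

**Further compounds**

F1 | step 5 | 5,7-bis(benzyloxy)-2-[4-[5-[5,7-bis(benzyloxy)-4-oxochroman-2-yl]-2-methoxyphenoxy]phenyl]chroman-4-one (bis-flavanone, mixture of diastereomers) | COc1ccc(C2CC(=O)c3c(OCc4ccccc4)cc(OCc4ccccc4)cc3O2)cc1Oc1ccc(C2CC(=O)c3c(OCc4ccccc4)cc(OCc4ccccc4)cc3O2)cc1
F0 | step 6 | none | none
F2 | step 2 | [3-(4-boronophenoxy)-4-methoxyphenyl]boronic acid | COc1ccc(B(O)O)cc1Oc1ccc(B(O)O)cc1
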